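A direct plan would keep ring A aromatic throughout: 4-(benzyloxy)-2,3,5,6-tetramethoxybenzaldehyde A1 would be joined at its formyl carbon to [(4-methoxyphenyl)ethynyl](phenyl)iodonium tosylate A2 under carbene catalysis to give the aryl ynone A3.
BCl3 would then remove the benzyl ether and one ortho methyl ether to give the dihydroxy ynone A4, and acid would close ring C by oxa-Michael addition of the new phenol to the ynone.
Its weakest steps would be:
- the carbene-catalysed alkynylation, because a 2,6-dimethoxybenzaldehyde would form a Breslow intermediate reluctantly and this coupling has no precedent on such an aldehyde;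
- the BCl3 dealkylation, because it would have to cleave the benzyl ether and exactly one of five methyl ethers on a substrate whose ynone is itself open to chloride addition under the Lewis acid;
- the preparation of A1 by ring halogenation and copper-mediated methoxylation, which would add steps but no complexity.

The new route closes ring C on a dearomatised ring A and aromatises ring A last. All six ring-A carbons come from tetramethoxy-1,4-benzoquinone: one carbonyl carbon becomes C4a by alkynylation, the para carbonyl survives as the C7 hydroxyl, and C5 and C8a are equivalent methoxy-bearing β-carbons of the dienone. In the key step the diketone enol oxygen displaces methoxide at C8a (O1–C8a bond, ring C) and zinc then expels the quinol acetate from C4a, aromatising ring A. No hindered aldehyde is coupled, no ether is cleaved and no ring halogenation is needed: the 7-OH is never protected and the surplus methoxy group leaves as methanol.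

Key step: step 4

Step 1
Reactants: 1 chloranil (2,3,5,6-tetrachloro-1,4-benzoquinone)
Product: 2 2,3,5,6-tetramethoxy-1,4-benzoquinone
Conditions: NaOMe (4.5 equiv), MeOH, 0 °C → reflux; AcOH quench
Reagents that add atoms: sodium methoxide, [Na+].[O-]C
Why: Fourfold addition–elimination of methoxide at the chlorine-bearing carbons of the quinone, each a vinylogous acid chloride, is a classical substitution of chloranil that needs no metal catalyst and should deliver all ring-A oxygens in one operation.

Step 2
Reactants: 2 2,3,5,6-tetramethoxy-1,4-benzoquinone; 3 ethynylmagnesium bromide (1.15 equiv)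
Product: 5 1-ethynyl-2,3,5,6-tetramethoxy-4-oxocyclohexa-2,5-dien-1-yl acetate, via bromomagnesium alkoxide 4 (not isolated)
Conditions: HC≡CMgBr (0.5 M in THF), THF, −40 → 0 °C; then Ac2O (3 equiv), DMAP (10 mol %), 0 °C → rt
Reagents that add atoms: acetic anhydride, CC(=O)OC(C)=O
Why: 1,2-Addition of an alkynyl Grignard reagent to one of the two equivalent quinone carbonyls (p-quinol synthesis) should stop after one addition because the alkoxide deactivates the remaining doubly vinylogous ester carbonyl, and acetylation of the magnesium alkoxide in the same flask caps the tertiary oxygen, which blocks retro-ethynylation and the 3(2H)-furanone closure open to a free γ-hydroxy ynone and provides the leaving group for the final aromatisation; the carbinol carbon carries two identical ring arms, so no stereocentre arises.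

Step 3
Reactants: 5 1-ethynyl-2,3,5,6-tetramethoxy-4-oxocyclohexa-2,5-dien-1-yl acetate; 6 4-methoxybenzoyl chloride (1.2 equiv)
Product: 7 2,3,5,6-tetramethoxy-1-[3-(4-methoxyphenyl)-3-oxoprop-1-yn-1-yl]-4-oxocyclohexa-2,5-dien-1-yl acetate
Conditions: PdCl2(PPh3)2 (2 mol %), CuI (4 mol %), Et3N (1.5 equiv), THF, rt, degassed
Reagents that add atoms: none
Why: Acyl Sonogashira coupling, in which the aroyl chloride adds oxidatively to zerovalent palladium, the copper acetylide of the terminal alkyne transmetalates and reductive elimination gives the ynone at room temperature, conditions under which the dienone and the tertiary acetate should be inert.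

Step 4
Reactants: 7 2,3,5,6-tetramethoxy-1-[3-(4-methoxyphenyl)-3-oxoprop-1-yn-1-yl]-4-oxocyclohexa-2,5-dien-1-yl acetate
Product: 11 7-hydroxy-4',5,6,8-tetramethoxyflavone, via enaminone 8 (not isolated), via diketone 9 (not isolated), via acetoxy dienone 10 (not isolated)
Conditions: Et2NH (1.1 equiv), THF, 0 °C; then TsOH·H2O (1.5 equiv), H2O (5 equiv), 40 °C; then NaOAc, AcOH, Zn dust (6 equiv), 0 °C → rt
Reagents that add atoms: water, O; diethylamine, CCNCC (its atoms stay only in intermediate 8)
Why: Proposed new method: diethylamine adds to the β-carbon of the ynone (the carbon bonded to the quinol carbon) and acid hydrolysis of enaminone 8 places the C4 oxygen (diketone 9); protonation of the cross-conjugated dienone at the C7 carbonyl then makes the methoxy-bearing β-carbon C8a an oxocarbenium-like electrophile, the enol oxygen on C2 adds to it and methanol is lost to give 10, and zinc finally transfers two electrons into the α-acetoxy ketone and dienone of 10, so that acetate leaves from C4a and ring A aromatises with the former quinone carbonyl as the C7 phenol. The closest known reaction types are the acid-catalysed alkoxy exchange on β-alkoxy enones and methoxyquinones, the amine–acid hydration of ynones to 1,3-diketones, and the zinc–acetic acid reductive aromatisation of p-quinol acetates (α-acyloxy ketone cleavage); new is their use on a quinol dienone to close a γ-pyrone. Ring C closes 6-exo-trig at the O1–C8a bond, while ring A is not closed but aromatised. The only stereocentre formed, C4a of 10, is racemic because C5 and C8a are enantiotopic, and it is destroyed in the aromatisation; the target has none. The step needs closure to the six-membered ring only: the capped quinol oxygen cannot form the otherwise favoured 3(2H)-furanone, attack from C3 would give a four-membered ring, and attack at C5 or C8a leads to the same product. The amine should choose the ynone over the dienone methoxy carbons because the ynone is by far the stronger acceptor at 0 °C with one equivalent, and zinc should spare the γ-pyrone because the aromatisation-driven loss of acetate is fast at room temperature.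

Compound list
1 | chloranil (2,3,5,6-tetrachlorocyclohexa-2,5-diene-1,4-dione) | O=C1C(Cl)=C(Cl)C(=O)C(Cl)=C1Cl | starting material
2 | 2,3,5,6-tetramethoxycyclohexa-2,5-diene-1,4-dione (tetramethoxy-1,4-benzoquinone) | COC1=C(OC)C(=O)C(OC)=C(OC)C1=O | intermediate
3 | ethynylmagnesium bromide | C#C[Mg]Br | starting material
4 | bromomagnesium 1-ethynyl-2,3,5,6-tetramethoxy-4-oxocyclohexa-2,5-dien-1-olate (not isolated) | C#CC1(O[Mg]Br)C(OC)=C(OC)C(=O)C(OC)=C1OC | intermediate
5 | 1-ethynyl-2,3,5,6-tetramethoxy-4-oxocyclohexa-2,5-dien-1-yl acetate | CC(=O)OC1(C#C)C(OC)=C(OC)C(=O)C(OC)=C1OC | intermediate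
6 | 4-methoxybenzoyl chloride | COc1ccc(cc1)C(Cl)=O | starting material
7 | 2,3,5,6-tetramethoxy-1-[3-(4-methoxyphenyl)-3-oxoprop-1-yn-1-yl]-4-oxocyclohexa-2,5-dien-1-yl acetate | COc1ccc(cc1)C(=O)C#CC1(OC(C)=O)C(OC)=C(OC)C(=O)C(OC)=C1OC | intermediate
8 | 1-[1-(diethylamino)-3-(4-methoxyphenyl)-3-oxoprop-1-en-1-yl]-2,3,5,6-tetramethoxy-4-oxocyclohexa-2,5-dien-1-yl acetate (not isolated; alkene geometry not fixed, the isomers interconvert) | CCN(CC)C(=CC(=O)c1ccc(OC)cc1)C1(OC(C)=O)C(OC)=C(OC)C(=O)C(OC)=C1OC | intermediate
9 | 2,3,5,6-tetramethoxy-1-[3-(4-methoxyphenyl)-3-oxopropanoyl]-4-oxocyclohexa-2,5-dien-1-yl acetate (not isolated; 1,3-diketone, drawn as the diketo tautomer) | COc1ccc(cc1)C(=O)CC(=O)C1(OC(C)=O)C(OC)=C(OC)C(=O)C(OC)=C1OC | intermediate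
10 | 5,6,8-trimethoxy-2-(4-methoxyphenyl)-4,7-dioxo-4,7-dihydro-4aH-chromen-4a-yl acetate (not isolated; racemic) | COc1ccc(cc1)C1=CC(=O)C2(OC(C)=O)C(OC)=C(OC)C(=O)C(OC)=C2O1 | intermediate
11 | 7-hydroxy-4',5,6,8-tetramethoxyflavone = 7-hydroxy-5,6,8-trimethoxy-2-(4-methoxyphenyl)-4H-chromen-4-one | COc1ccc(-c2cc(=O)c3c(OC)c(OC)c(O)c(OC)c3o2)cc1 | target

Total step count: 4. Longest linear sequence: 4 steps (1 → 2 → 5 → 7 → 11).

Steps most likely to fail

Step 4 (proposed new method). Hydrolysis of a ring methoxy group or of the acetate by the aqueous acid may outrun the intramolecular displacement at C8a, so that ring C is not closed before the reduction. The fallback uses known chemistry and sets out from 7. Amine addition and hydrolysis as above would give diketone 9, and zinc in acetic acid applied directly to 9 would give, by reductive aromatisation of the quinol acetate, 1-(4-hydroxy-2,3,5,6-tetramethoxyphenyl)-3-(4-methoxyphenyl)propane-1,3-dione F1. BCl3 in CH2Cl2 would then cleave one of the two equivalent methyl ethers ortho to the ring-A carbonyl to give 1-(2,4-dihydroxy-3,5,6-trimethoxyphenyl)-3-(4-methoxyphenyl)propane-1,3-dione F2. The boron chelate formed after the first cleavage should protect the second ortho ether, and the diketone, unlike an ynone, offers no site for chloride addition. Cyclodehydration with H2SO4 in AcOH would return to the route at 11. This fallback gives up the ether-cleavage-free closure.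

Step 2. The Grignard reagent may reduce the quinone by single-electron transfer or attack a methoxy-bearing carbon, and acetylation of the hindered magnesium alkoxide may stay incomplete. The fallback sets out from 2 with a capped, less reducing organolithium. Lithium (trimethylsilyl)acetylide (from ethynyltrimethylsilane and n-BuLi, THF, −78 °C), followed by Ac2O in the same flask, would give 2,3,5,6-tetramethoxy-4-oxo-1-[(trimethylsilyl)ethynyl]cyclohexa-2,5-dien-1-yl acetate F3. Desilylation with TBAF buffered by AcOH (THF, 0 °C) would return to the route at 5.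

Step 3. Zerovalent palladium may ionise the tertiary propargylic acetate instead of the acyl chloride, or the alkyne may homocouple oxidatively. The fallback sets out from 5 and avoids palladium. Zn(OTf)2 and Et3N would add the terminal alkyne to 4-methoxybenzaldehyde to give the racemic propargylic alcohol 1-[3-hydroxy-3-(4-methoxyphenyl)prop-1-yn-1-yl]-2,3,5,6-tetramethoxy-4-oxocyclohexa-2,5-dien-1-yl acetate F4. Oxidation with MnO2 in CH2Cl2 would return to the route at 7.

Further compounds
F1 | step 4 | 1-(4-hydroxy-2,3,5,6-tetramethoxyphenyl)-3-(4-methoxyphenyl)propane-1,3-dione | COc1ccc(cc1)C(=O)CC(=O)c1c(OC)c(OC)c(O)c(OC)c1OC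
F2 | step 4 | 1-(2,4-dihydroxy-3,5,6-trimethoxyphenyl)-3-(4-methoxyphenyl)propane-1,3-dione | COc1ccc(cc1)C(=O)CC(=O)c1c(O)c(OC)c(O)c(OC)c1OC
F3 | step 2 | 2,3,5,6-tetramethoxy-4-oxo-1-[(trimethylsilyl)ethynyl]cyclohexa-2,5-dien-1-yl acetate | C[Si](C)(C)C#CC1(OC(C)=O)C(OC)=C(OC)C(=O)C(OC)=C1OC
F4 | step 3 | 1-[3-hydroxy-3-(4-methoxyphenyl)prop-1-yn-1-yl]-2,3,5,6-tetramethoxy-4-oxocyclohexa-2,5-dien-1-yl acetate (racemic) | COc1ccc(cc1)C(O)C#CC1(OC(C)=O)C(OC)=C(OC)C(=O)C(OC)=C1OC
A1 | direct plan | 4-(benzyloxy)-2,3,5,6-tetramethoxybenzaldehyde | O=Cc1c(OC)c(OC)c(OCc2ccccc2)c(OC)c1OC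
A2 | direct plan | [(4-methoxyphenyl)ethynyl](phenyl)iodonium tosylate | COc1ccc(cc1)C#C[I+]c1ccccc1.Cc1ccc(cc1)S(=O)(=O)[O-]
A3 | direct plan | 1-[4-(benzyloxy)-2,3,5,6-tetramethoxyphenyl]-3-(4-methoxyphenyl)prop-2-yn-1-one | COc1ccc(cc1)C#CC(=O)c1c(OC)c(OC)c(OCc2ccccc2)c(OC)c1OC
A4 | direct plan | 1-(2,4-dihydroxy-3,5,6-trimethoxyphenyl)-3-(4-methoxyphenyl)prop-2-yn-1-one | COc1ccc(cc1)C#CC(=O)c1c(O)c(OC)c(O)c(OC)c1OC
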